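The target is cut at the bond between the ether oxygen on C3 of ring B (the ring whose hydroxyl sits ortho to that oxygen) and the ipso carbon C1 of the para-phenylene ring C. Putting one carbonyl carbon back there turns the strained 16-membered diaryl ether into a relaxed 17-membered aryl benzoate, which an ordinary macrolactonisation can close. The key step then removes that carbon as CO at nickel. This forms the O–C1 (ring C) bond and contracts the ring in one operation. The precursor is the tri-O-methyl macrolactone with both ethylene bridges saturated and the A–D biaryl in place. It comes from two Wittig reactions and one Suzuki coupling.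

Key step: step 9

Ring lettering: A = biaryl ring with its oxygen para to the biaryl bond; B = ring with the bridge at C1, the ether oxygen at C3 and the hydroxyl at C4; C = para-phenylene ring; D = biaryl ring with its oxygen ortho to the biaryl bond.
Remark: the target is written without stereodescriptors, so the hindered A–D biaryl axis is treated as stereochemically undefined (racemic or interconverting) and no stereocontrol is planned; the stilbene intermediates are carried as E/Z mixtures and drawn without alkene descriptors, because step 6 erases the geometry.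

Step 1
Reactants: 1 [4-(methoxycarbonyl)benzyl]triphenylphosphonium bromide (ring C unit); 2 2-bromo-3-methoxybenzaldehyde (ring D unit)
Product: 4 methyl 4-[2-(2-bromo-3-methoxyphenyl)ethenyl]benzoate (E/Z mixture), via phosphorus ylide 3 (not isolated)
Conditions: K2CO3, 18-crown-6 (cat.), CH2Cl2, reflux
Reagents that add atoms: none
Why: Wittig olefination of the only aldehyde present by the ester-stabilised benzylic ylide 3, generated under mild solid–liquid carbonate conditions that should leave the methyl ester and the aryl bromide untouched, the alkene geometry being of no consequence.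

Step 2
Reactants: 4 methyl 4-[2-(2-bromo-3-methoxyphenyl)ethenyl]benzoate; 5 2-formyl-4-methoxyphenylboronic acid (ring A unit)
Product: 6 methyl 4-[2-(2'-formyl-4',6-dimethoxybiphenyl-2-yl)ethenyl]benzoate (E/Z mixture)
Conditions: Pd(OAc)2 (3 mol %), SPhos (6 mol %), K3PO4, toluene/H2O, 90 °C
Reagents that add atoms: none
Why: Suzuki–Miyaura coupling in which the bulky electron-rich biarylphosphine SPhos should allow oxidative addition and transmetalation at the doubly ortho-flanked bromide fast enough to outrun protodeboronation of 5 (used in excess), while ester, aldehyde and stilbene are inert to zerovalent palladium and phosphate base.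

Step 3
Reactants: 7 3-(benzyloxy)-4-methoxybenzaldehyde (ring B unit)
Product: 8 [3-(benzyloxy)-4-methoxyphenyl]methanol
Conditions: NaBH4, MeOH, 0 °C to rt
Reagents that add atoms: none
Why: Borohydride reduction of an aromatic aldehyde to the benzylic alcohol, which should leave both aryl ethers untouched.

Step 4
Reactants: 8 [3-(benzyloxy)-4-methoxyphenyl]methanol
Product: 9 [3-(benzyloxy)-4-methoxybenzyl]triphenylphosphonium bromide
Conditions: PPh3·HBr, MeCN, reflux
Reagents that add atoms: triphenylphosphine hydrobromide, [Br-].c1ccc(cc1)[PH+](c1ccccc1)c1ccccc1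
Why: Direct conversion of a benzylic alcohol into its phosphonium salt (SN1-type substitution): HBr ionises the alcohol, whose cation is stabilised by the para-methoxy group, PPh3 captures it, and the weakly acidic medium should spare the benzyl ether.

Step 5
Reactants: 6 methyl 4-[2-(2'-formyl-4',6-dimethoxybiphenyl-2-yl)ethenyl]benzoate; 9 [3-(benzyloxy)-4-methoxybenzyl]triphenylphosphonium bromide
Product: 11 methyl 4-{2-[2'-{2-[3-(benzyloxy)-4-methoxyphenyl]ethenyl}-4',6-dimethoxybiphenyl-2-yl]ethenyl}benzoate (E/Z mixture at both alkenes), via phosphorus ylide 10 (not isolated)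
Conditions: K2CO3, 18-crown-6 (cat.), CH2Cl2, reflux
Reagents that add atoms: none
Why: Wittig olefination: 6 offers a single aldehyde, on ring A, so the ring B unit can only be joined at the correct position, and the carbonate conditions should again spare the methyl ester.

Step 6
Reactants: 11 bis-stilbene benzyl ether
Product: 12 methyl 4-{2-[2'-[2-(3-hydroxy-4-methoxyphenyl)ethyl]-4',6-dimethoxybiphenyl-2-yl]ethyl}benzoate
Conditions: H2 (1 atm), 10% Pd/C, EtOAc/MeOH, rt
Reagents that add atoms: none
Why: Heterogeneous catalytic hydrogenation combined with hydrogenolysis: one operation should saturate both stilbene double bonds and remove the O-benzyl group, which unmasks only the ring B C3 phenol, while the methyl ethers and the methyl ester are inert.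

Step 7
Reactants: 12 hydroxy methyl ester
Product: 14 4-{2-[2'-[2-(3-hydroxy-4-methoxyphenyl)ethyl]-4',6-dimethoxybiphenyl-2-yl]ethyl}benzoic acid (seco acid), via dilithium salt 13 (not isolated)
Conditions: LiOH, THF/MeOH/H2O, 50 °C; then 1 M HCl
Reagents that add atoms: lithium hydroxide, [Li+].[OH-]
Why: Saponification of a methyl benzoate by acyl–oxygen cleavage with hydroxide, followed by acidification, with no other base-sensitive group in the molecule.

Step 8
Reactants: 14 seco acid
Product: 16 macrolactone (17-membered; ring C benzoate of the ring B C3 phenol, three methyl ethers), via mixed anhydride 15 (not isolated)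
Conditions: 2-methyl-6-nitrobenzoic anhydride (MNBA), DMAP, CH2Cl2, syringe-pump addition of 14, 1 mM final concentration, rt to 40 °C
Reagents that add atoms: none
Why: Shiina macrolactonisation: slow addition keeps the concentration of mixed anhydride 15 very low, DMAP transfers the less hindered acyl group to the ring B phenol, and the two flexible ethylene bridges together with the extra ester atom should make the 17-membered ring easy to close.

Step 9
Reactants: 16 macrolactone
Product: 19 trimethyl ether of the target (16-membered diaryl ether macrocycle), via acylnickel aryloxide 17 (not isolated), via arylnickel aryloxide 18 (not isolated)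
Conditions: Ni(cod)2 (20 mol %), 3,4-bis(dicyclohexylphosphino)thiophene (dcypt, 40 mol %), K3PO4 (1.5 equiv), mesitylene (5 mM), 160 °C, slow argon sweep
Reagents that add atoms: none
Why: Proposed new method: the electron-rich chelate Ni(dcypt), zerovalent nickel, should insert into the acyl C–O bond of the aryl benzoate to give the 18-membered acylnickel aryloxide 17 (divalent nickel), aryl migration and loss of CO give the 17-membered arylnickel aryloxide 18, and C–O reductive elimination releases 19 and regenerates zerovalent nickel. The closest known reaction type is the decarbonylative etherification of open-chain aryl arenecarboxylates with Ni(cod)2 or Pd(OAc)2 and dcypt, which runs best with 2-azinecarboxylates; a plain 4-alkylbenzoate inside a macrolactone has not been shown, whereas insertion and CO loss on simple phenyl benzoates are established by the related decarbonylative borylations and arylations, so the untested event is the final reductive elimination. The 16-membered ring is closed by ring contraction, the chelating ligand holding C1 of ring C and the ring B oxygen cis on nickel so that both termini stay tethered throughout and the para-phenylene strain is paid only in the irreversible, CO-driven last event. No stereocentre is created. The step needs acyl C–O cleavage to beat cleavage of the ring B aryl–O bond and of the three aryl–OMe bonds, which is secured by the much weaker acyl–OAr bond, by the electron-rich character of rings A, B and D, and by the absence from 16 of any hydride source, organometallic partner, halide, alkene or free OH that could trap an off-path nickel species. High dilution suppresses aryloxide exchange between nickel centres, the argon sweep removes CO before it blocks the catalyst, the electron-rich guaiacol-type aryloxide favours reductive elimination, and nickel is chosen over palladium because palladium with this ligand is known to shift aryl ester groups around the arene.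

Step 10
Reactants: 19 trimethyl ether of the target
Product: 21 target, via tris(dibromoboryl) ether 20 (not isolated)
Conditions: BBr3 (excess), CH2Cl2, −78 °C to rt; then H2O
Reagents that add atoms: none
Why: Lewis-acid ether cleavage with BBr3: each methyl ether is activated at oxygen and demethylated by bromide in an SN2 step at the methyl carbon to give 20, which water hydrolyses, whereas the diaryl ether offers no sp3 carbon for attack and should survive.

Compound list
1 | [4-(methoxycarbonyl)benzyl]triphenylphosphonium bromide | COC(=O)c1ccc(C[P+](c2ccccc2)(c2ccccc2)c2ccccc2)cc1.[Br-] | starting material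
2 | 2-bromo-3-methoxybenzaldehyde | COc1cccc(C=O)c1Br | starting material
3 | [4-(methoxycarbonyl)benzylidene]triphenylphosphorane | COC(=O)c1ccc(C=P(c2ccccc2)(c2ccccc2)c2ccccc2)cc1 | intermediate
4 | methyl 4-[2-(2-bromo-3-methoxyphenyl)ethenyl]benzoate (E/Z mixture) | COC(=O)c1ccc(C=Cc2cccc(OC)c2Br)cc1 | intermediate
5 | 2-formyl-4-methoxyphenylboronic acid | COc1ccc(B(O)O)c(C=O)c1 | starting material
6 | methyl 4-[2-(2'-formyl-4',6-dimethoxybiphenyl-2-yl)ethenyl]benzoate (E/Z mixture) | COC(=O)c1ccc(C=Cc2cccc(OC)c2-c2ccc(OC)cc2C=O)cc1 | intermediate
7 | 3-(benzyloxy)-4-methoxybenzaldehyde | COc1ccc(C=O)cc1OCc1ccccc1 | starting material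
8 | [3-(benzyloxy)-4-methoxyphenyl]methanol | COc1ccc(CO)cc1OCc1ccccc1 | intermediate
9 | [3-(benzyloxy)-4-methoxybenzyl]triphenylphosphonium bromide | COc1ccc(C[P+](c2ccccc2)(c2ccccc2)c2ccccc2)cc1OCc1ccccc1.[Br-] | intermediate
10 | [3-(benzyloxy)-4-methoxybenzylidene]triphenylphosphorane | COc1ccc(C=P(c2ccccc2)(c2ccccc2)c2ccccc2)cc1OCc1ccccc1 | intermediate
11 | methyl 4-{2-[2'-{2-[3-(benzyloxy)-4-methoxyphenyl]ethenyl}-4',6-dimethoxybiphenyl-2-yl]ethenyl}benzoate (E/Z mixture at both alkenes) | COC(=O)c1ccc(C=Cc2cccc(OC)c2-c2ccc(OC)cc2C=Cc2ccc(OC)c(OCc3ccccc3)c2)cc1 | intermediate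
12 | methyl 4-{2-[2'-[2-(3-hydroxy-4-methoxyphenyl)ethyl]-4',6-dimethoxybiphenyl-2-yl]ethyl}benzoate | COC(=O)c1ccc(CCc2cccc(OC)c2-c2ccc(OC)cc2CCc2ccc(OC)c(O)c2)cc1 | intermediate
13 | dilithium carboxylate phenolate of the seco acid | [Li+].[Li+].[O-]C(=O)c1ccc(CCc2cccc(OC)c2-c2ccc(OC)cc2CCc2ccc(OC)c([O-])c2)cc1 | intermediate
14 | 4-{2-[2'-[2-(3-hydroxy-4-methoxyphenyl)ethyl]-4',6-dimethoxybiphenyl-2-yl]ethyl}benzoic acid (seco acid) | OC(=O)c1ccc(CCc2cccc(OC)c2-c2ccc(OC)cc2CCc2ccc(OC)c(O)c2)cc1 | intermediate
15 | mixed anhydride of the seco acid and 2-methyl-6-nitrobenzoic acid | Cc1cccc([N+](=O)[O-])c1C(=O)OC(=O)c1ccc(CCc2cccc(OC)c2-c2ccc(OC)cc2CCc2ccc(OC)c(O)c2)cc1 | intermediate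
16 | 17-membered macrolactone, ring C benzoate of the ring B phenol, tri-O-methyl | COc1ccc2c(c1)CCc1ccc(OC)c(c1)OC(=O)c1ccc(cc1)CCc1cccc(OC)c1-2 | intermediate
17 | 18-membered (dcypt)nickel acyl aryloxide, divalent nickel | COc1ccc2c(c1)CCc1ccc(OC)c(c1)O[Ni-2]3([P+](C4CCCCC4)(C4CCCCC4)c4cscc4[P+]3(C3CCCCC3)C3CCCCC3)C(=O)c1ccc(cc1)CCc1cccc(OC)c1-2 | intermediate
18 | 17-membered (dcypt)nickel aryl aryloxide, divalent nickel | COc1ccc2c(c1)CCc1ccc(OC)c(c1)O[Ni-2]3([P+](C4CCCCC4)(C4CCCCC4)c4cscc4[P+]3(C3CCCCC3)C3CCCCC3)c1ccc(cc1)CCc1cccc(OC)c1-2 | intermediate
19 | trimethyl ether of the target | COc1ccc2c(c1)CCc1ccc(OC)c(c1)Oc1ccc(cc1)CCc1cccc(OC)c1-2 | intermediate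
20 | tris(O-dibromoboryl) derivative of the target | BrB(Br)Oc1ccc2c(c1)CCc1ccc(OB(Br)Br)c(c1)Oc1ccc(cc1)CCc1cccc(OB(Br)Br)c1-2 | intermediate
21 | target | Oc1ccc2c(c1)CCc1ccc(O)c(c1)Oc1ccc(cc1)CCc1cccc(O)c1-2 | target

Total step count: 10.
Longest linear sequence: 8 steps (steps 1, 2, 5, 6, 7, 8, 9, 10; the branch through steps 3 and 4 followed by steps 5 to 10 is equally long).

Steps most likely to fail

Step 9 (key step).
- **What may go wrong:** The cycle may stall after CO loss, because aryl–oxygen reductive elimination from divalent nickel is slow for an electron-neutral aryl group and must also build the ring strain. The long-lived arylnickel species could then be protonated, or could exchange aryloxide between metal centres and cause ring opening or oligomerisation. Retained CO could also deactivate the catalyst.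
- **Fallback (known chemistry), from 16 back to 19:** The doubtful reductive elimination at nickel is replaced by boron transfer, and the ether bond is then made at copper.
  - Nickel-catalysed decarbonylative borylation of the aryl ester is established for plain phenyl benzoates (B2pin2, Ni(cod)2, trialkylphosphine or N-heterocyclic carbene ligand, carbonate base, dioxane, 160 °C). It should open 16 to the C,O-bis(pinacolboryl) seco compound F1.
  - Aqueous work-up hydrolyses the O–B bond of that compound to give the phenol pinacol boronate F2.
  - Transfer of the pinacol unit to excess methylboronic acid (dilute HCl, acetone/H2O, evaporation) should give the phenol boronic acid F3.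
  - An intramolecular Chan–Lam coupling (Cu(OAc)2, pyridine, 4 Å molecular sieves, CH2Cl2, air, high dilution), a reaction type known for macrocyclic diaryl ethers, should close the 16-membered ring to 19.

Step 8.
- **What may go wrong:** Intermolecular acylation may compete with ring closure and lead to oligomerisation, or the phenol may be capped by the activating reagent.
- **Fallback, from 6 back to 16:** The ester bond is made first in a bimolecular reaction, and the ring is closed instead at the A–B bridge by C=C formation.
  - Selective hydrogenation of the stilbene of 6 over Pd/C poisoned with diphenyl sulfide, which spares aromatic aldehydes, should give the saturated aldehyde ester F4.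
  - LiOH should give the aldehyde acid F5.
  - Steglich esterification with isovanillin (EDC·HCl, DMAP, CH2Cl2) should give the dialdehyde aryl ester F6.
  - Intramolecular McMurry coupling (TiCl4, Zn, THF, reflux, slow addition), a proven ring closure for macrocyclic bis(bibenzyls), should give the macrocyclic stilbene lactone F7.
  - Hydrogenation (H2, Pd/C) should then deliver 16.

Step 2.
- **What may go wrong:** Protodeboronation of the ortho-formyl boronic acid may outrun the slow transmetalation at a bromide flanked by methoxy and styryl groups.
- **Fallback, from 5 and 2 back to 6:** The biaryl is made before the first Wittig reaction, with the ring A aldehyde masked in the boron partner.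
  - NaBH4 reduction of 5 with spontaneous dehydration should give 5-methoxy-1,3-dihydro-2,1-benzoxaborol-1-ol F8, which no longer carries the destabilising formyl group.
  - Suzuki–Miyaura coupling of this partner with the less hindered, aldehyde-activated bromide 2 (Pd(OAc)2, SPhos, K3PO4, dioxane/H2O) should give the hydroxymethyl biaryl aldehyde F9.
  - Wittig reaction with 1 at its only aldehyde should give the stilbene alcohol F10.
  - MnO2 oxidation of the benzylic alcohol should return to 6.

Further compounds
F1 | step 9 | C,O-bis(pinacolboryl) seco compound | CC1(C)OB(OC1(C)C)c1ccc(CCc2cccc(OC)c2-c2ccc(OC)cc2CCc2ccc(OC)c(OB3OC(C)(C)C(C)(C)O3)c2)cc1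
F2 | step 9 | phenol pinacol boronate | CC1(C)OB(OC1(C)C)c1ccc(CCc2cccc(OC)c2-c2ccc(OC)cc2CCc2ccc(OC)c(O)c2)cc1
F3 | step 9 | phenol boronic acid | OB(O)c1ccc(CCc2cccc(OC)c2-c2ccc(OC)cc2CCc2ccc(OC)c(O)c2)cc1
F4 | step 8 | methyl 4-[2-(2'-formyl-4',6-dimethoxybiphenyl-2-yl)ethyl]benzoate | COC(=O)c1ccc(CCc2cccc(OC)c2-c2ccc(OC)cc2C=O)cc1
F5 | step 8 | 4-[2-(2'-formyl-4',6-dimethoxybiphenyl-2-yl)ethyl]benzoic acid | OC(=O)c1ccc(CCc2cccc(OC)c2-c2ccc(OC)cc2C=O)cc1
F6 | step 8 | 5-formyl-2-methoxyphenyl 4-[2-(2'-formyl-4',6-dimethoxybiphenyl-2-yl)ethyl]benzoate | COc1ccc(C=O)cc1OC(=O)c1ccc(CCc2cccc(OC)c2-c2ccc(OC)cc2C=O)cc1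
F7 | step 8 | 17-membered macrolactone with a stilbene A–B bridge (alkene geometry open) | COc1ccc2c(c1)C=Cc1ccc(OC)c(c1)OC(=O)c1ccc(cc1)CCc1cccc(OC)c1-2
F8 | step 2 | 5-methoxy-1,3-dihydro-2,1-benzoxaborol-1-ol | COc1ccc2B(O)OCc2c1
F9 | step 2 | 2'-(hydroxymethyl)-4',6-dimethoxybiphenyl-2-carbaldehyde | COc1ccc(c(CO)c1)-c1c(OC)cccc1C=O
F10 | step 2 | methyl 4-{2-[2'-(hydroxymethyl)-4',6-dimethoxybiphenyl-2-yl]ethenyl}benzoate (E/Z mixture) | COC(=O)c1ccc(C=Cc2cccc(OC)c2-c2ccc(OC)cc2CO)cc1
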